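Assumption: the SMILES has no stereocentre, so jaspaquinol is achiral. "Single enantiomer" is taken to mean the single (2E,6E) geometric isomer, and the two trisubstituted alkenes are the only stereo-elements to control.

## Retrosynthetic overview
1. The target comes from its bis-TBS ether by fluoride deprotection. No oxidation or acid is used at the end, so no chroman or quinone forms.
2. Key disconnection (new reaction): the aryl–CH2 bond and the C2=C3 E-geometry are made together by Ni-catalysed 1,4-hydroarylation of a 2-substituted 1,3-diene with a hydroquinone-derived arylboronate.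
3. The 2-substituted diene comes from a terminal 1,5-enyne by ene–yne metathesis with ethylene.
4. The 1,5-enyne comes from Negishi sp2–sp3 coupling of an (E)-alkenyl iodide with a homopropargylzinc. The C6=C7 E-geometry comes from Zr-catalysed methylalumination of the alkyne made from dihydro-β-ionone.
5. No ring is formed. The trimethylcyclohexene (dihydro-β-ionone) and the arene (bromohydroquinone) are both purchased.

## Route

**Step 1**
Reactants: 1, dihydro-β-ionone [4-(2,6,6-trimethylcyclohex-1-en-1-yl)butan-2-one]
Product: 2, 2-(but-3-yn-1-yl)-1,3,3-trimethylcyclohex-1-ene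
Conditions: LDA (1.1 equiv), THF, −78 °C; ClP(O)(OEt)2, −78 °C to rt; then LDA (2.3 equiv), −78 °C to rt; H2O
Reagents that add atoms: none (the phosphate is installed and then eliminated)
Why: Kinetic CH3-side enolisation, O-phosphorylation and LDA-induced E2 elimination of the enol phosphate (Negishi methyl ketone to terminal alkyne conversion) give the alkyne, and the hindered tetrasubstituted ring alkene is inert to amide base.

**Step 2**
Reactants: 2
Product: 3, 2-[(3E)-4-iodo-3-methylbut-3-en-1-yl]-1,3,3-trimethylcyclohex-1-ene
Conditions: Me3Al (2 equiv), Cp2ZrCl2 (25 mol %), CH2Cl2, 0 °C to rt; then I2, THF, −30 to 0 °C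
Reagents that add atoms: trimethylaluminium C[Al](C)C (CH3); iodine II (I)
Why: Zr-catalysed methylalumination (Negishi carboalumination) is a syn addition that puts Me on the internal carbon and Al on the terminal carbon, and iodinolysis proceeds with retention, so the C6=C7 alkene is set ≥98% E while the ring alkene does not react.

**Step 3**
Reactants: 3; 4, 4-bromo-1-(trimethylsilyl)but-1-yne
Product: 5, trimethyl[(5E)-6-methyl-8-(2,6,6-trimethylcyclohex-1-en-1-yl)oct-5-en-1-yn-1-yl]silane
Conditions: 4, Mg, THF; ZnBr2 (organozinc formed in situ, not isolated); then 3, Pd(dppf)Cl2 (3 mol %), THF, rt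
Reagents that add atoms: 4, used as 4-(trimethylsilyl)but-3-ynylzinc bromide C[Si](C)(C)C#CCC[Zn]Br
Why: In this Negishi C(sp2)–C(sp3) cross-coupling, oxidative addition and reductive elimination retain the alkenyl geometry, dppf suppresses β-hydride elimination, and TMS masks the acidic alkyne C–H.

**Step 4**
Reactants: 5
Product: 6, 1,3,3-trimethyl-2-[(3E)-3-methyloct-3-en-7-yn-1-yl]cyclohex-1-ene
Conditions: K2CO3, MeOH, rt
Reagents that add atoms: none
Why: Methoxide-mediated protiodesilylation of the alkynylsilane touches nothing else in this hydrocarbon.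

**Step 5**
Reactants: 6
Product: 7, 1,3,3-trimethyl-2-[(3E)-3-methyl-7-methylidenenona-3,8-dien-1-yl]cyclohex-1-ene
Conditions: Grubbs II (5 mol %), ethylene (4 atm), CH2Cl2, rt
Reagents that add atoms: ethylene C=C
Why: Ene–yne cross-metathesis with ethylene converts R–C≡CH into R–C(=CH2)–CH=CH2, the tri- and tetrasubstituted alkenes are too hindered for the Ru carbene, and ring-closing on the 1,5-enyne would require a cyclobutene.

**Step 6**
Reactants: 8, 2-bromobenzene-1,4-diol (bromohydroquinone)
Product: 9, 2-bromo-1,4-bis(tert-butyldimethylsilyloxy)benzene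
Conditions: TBSCl (2.5 equiv), imidazole (5 equiv), DMF, rt
Reagents that add atoms: TBSCl CC(C)(C)[Si](C)(C)Cl
Why: Standard imidazole-promoted silyl ether formation blocks both phenols and prevents hydroquinone/quinone redox chemistry in the metal-catalysed steps.

**Step 7**
Reactants: 9
Product: 10, 2-[2,5-bis(tert-butyldimethylsilyloxy)phenyl]-4,4,5,5-tetramethyl-1,3,2-dioxaborolane
Conditions: B2pin2 (1.3 equiv), Pd(dppf)Cl2 (4 mol %), KOAc (3 equiv), 1,4-dioxane, 85 °C
Reagents that add atoms: bis(pinacolato)diboron CC1(C)OB(OC1(C)C)B2OC(C)(C)C(C)(C)O2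
Why: Miyaura borylation with the weak base KOAc leaves aryl TBS ethers intact and avoids the retro-Brook silyl migration possible with an ortho-lithiated aryl silyl ether.

**Step 8 (key step, new)**
Reactants: 7; 10 (1.5 equiv)
Product: 11, 1,4-bis(tert-butyldimethylsilyloxy)-2-[(2E,6E)-3,7-dimethyl-9-(2,6,6-trimethylcyclohex-1-en-1-yl)nona-2,6-dien-1-yl]benzene
Conditions: Ni(cod)2 (10 mol %), PCy3 (12 mol %), MeOH (10 equiv), THF, 40 °C, 7 added slowly over 2 h
Reagents that add atoms: 10 (aryl group); methanol CO supplies only H
Why: Proposed new method: a Ni(0)-catalysed, redox-neutral, E-stereospecific 1,4-hydroarylation of a 2-alkyl-1,3-diene, in which (Cy3P)Ni(0) binds only the unhindered diene of 7 as its s-cis η4 complex, MeOH delivers H (ligand-to-ligand hydrogen transfer) to the =CH2 on the substituted carbon (largest HOMO coefficient, most substituted allyl) to give a π-allyl–Ni–OMe with the new CH3 anti and the chain syn, Ni–OMe/ArBpin transmetalation is followed by C–C reductive elimination at the primary terminus (the tertiary terminus cannot accommodate the ortho-silyloxy aryl) so that CH3 ends cis and the chain trans to CH2Ar (= E), this geometry is kinetically locked because syn/anti exchange would need a tertiary σ-allyl nickel, and competing allyl methyl ether formation is reversible while C–C formation is not; the closest known reaction types are Ni(0)/alcohol 1,2-hydroarylation of styrenes and 1-aryl dienes with arylborons, Ni- and Fe-catalysed stereoselective 1,4-hydroboration of dienes via s-cis complexes, and stereoretentive Suzuki coupling of geranyl electrophiles, whereas 1,4-selectivity on 2-alkyl dienes with control of trisubstituted-alkene geometry has not been shown.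

**Step 9**
Reactants: 11
Product: 12, jaspaquinol, 2-[(2E,6E)-3,7-dimethyl-9-(2,6,6-trimethylcyclohex-1-en-1-yl)nona-2,6-dien-1-yl]benzene-1,4-diol
Conditions: TBAF (2.5 equiv), AcOH (2.5 equiv), degassed THF, 0 °C, Ar; aqueous Na2S2O4 wash
Reagents that add atoms: none
Why: Buffered fluoride desilylation of aryl silyl ethers is non-acidic (no chroman formation, no alkene migration) and non-oxidative, and the dithionite wash reduces any trace of quinone, so both E-alkenes are untouched.

## Compound list
| No. | Name | SMILES | Role |
|---|---|---|---|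
| 1 | dihydro-β-ionone | CC1=C(CCC(C)=O)C(C)(C)CCC1 | starting material |
| 2 | 2-(but-3-yn-1-yl)-1,3,3-trimethylcyclohex-1-ene | CC1=C(CCC#C)C(C)(C)CCC1 | intermediate |
| 3 | 2-[(3E)-4-iodo-3-methylbut-3-en-1-yl]-1,3,3-trimethylcyclohex-1-ene | CC1=C(CC/C(C)=C/I)C(C)(C)CCC1 | intermediate |
| 4 | 4-bromo-1-(trimethylsilyl)but-1-yne | C[Si](C)(C)C#CCCBr | starting material |
| 5 | TMS-protected (E)-1,5-enyne | CC1=C(CC/C(C)=C/CCC#C[Si](C)(C)C)C(C)(C)CCC1 | intermediate |
| 6 | terminal (E)-1,5-enyne | CC1=C(CC/C(C)=C/CCC#C)C(C)(C)CCC1 | intermediate |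
| 7 | (E)-2-substituted 1,3-diene (tetraene) | CC1=C(CC/C(C)=C/CCC(=C)C=C)C(C)(C)CCC1 | intermediate |
| 8 | bromohydroquinone | Oc1ccc(O)c(Br)c1 | starting material |
| 9 | 2-bromo-1,4-bis(TBSO)benzene | CC(C)(C)[Si](C)(C)Oc1ccc(O[Si](C)(C)C(C)(C)C)c(Br)c1 | intermediate |
| 10 | 2,5-bis(TBSO)phenyl-Bpin | CC(C)(C)[Si](C)(C)Oc1ccc(O[Si](C)(C)C(C)(C)C)c(c1)B2OC(C)(C)C(C)(C)O2 | intermediate |
| 11 | jaspaquinol bis-TBS ether (2E,6E) | CC1=C(CC/C(C)=C/CC/C(C)=C/Cc2cc(O[Si](C)(C)C(C)(C)C)ccc2O[Si](C)(C)C(C)(C)C)C(C)(C)CCC1 | intermediate |
| 12 | jaspaquinol (2E,6E; achiral) | CC1=C(CC/C(C)=C/CC/C(C)=C/Cc2cc(O)ccc2O)C(C)(C)CCC1 | target |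

## Summary
Total step count: 9.
Longest linear sequence: 7 steps (1 → 2 → 3 → 5 → 6 → 7 → 11 → 12, i.e. Steps 1–5, 8 and 9).

Steps most likely to fail:
1. **Step 8 (new hydroarylation).** The risks are E/Z erosion, branched or 4,1-regioisomers, diene isomerisation or oligomerisation, and slow transmetalation of the ortho-silyloxy boronate.
   - Fallback (known chemistry): go back to enyne 6 and carry out Zr-catalysed methylalumination.
   - Couple the (E)-alkenylalane in situ with commercial 2,5-dimethoxybenzyl chloride under Pd(PPh3)4 catalysis (alkenyl–benzyl Negishi coupling).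
   - Finish with CAN oxidation to the quinone and Na2S2O4 reduction to 12.
2. **Step 5 (ene–yne metathesis).** The risks are catalyst death under ethylene, incomplete conversion, and loss of the diene to oligomerisation.
   - Fallback: bromoborate 6 with B-bromo-9-BBN and protonolyse with AcOH to give the 2-bromo-1-alkene.
   - Pd-catalysed vinylation with vinylzinc bromide then gives 7.
3. **Step 3 (sp2–sp3 Negishi coupling).** The risks are poor organozinc formation, β-hydride elimination and homocoupling.
   - Fallback without cross-coupling: convert the alkenylalane from 2 into its n-BuLi ate complex and open ethylene oxide to give the (E)-homoallylic alcohol.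
   - Make the iodide with I2/PPh3/imidazole, then displace it with lithium acetylide–ethylenediamine in DMSO to give 6.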